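**Plan**
- **Hardest feature:** two prenyl groups must each go to one specific CH of an acid- and oxidant-sensitive pentahydroxyflavone: C8 (not C6) on ring A and C5' (not C2' or C6') on ring B.
- **Enabling feature:** C8 and C5' each lie ortho to O7 and O4'. These two hydroxyls are conjugated with the C4 carbonyl of ring C (vinylogous acids), so they are the most acidic OH groups and can be addressed as a pair. C3' is blocked by oxygen.
- **Retrosynthesis:** C8–CH2 and C5'–CH2 are cut together by a twofold retro-[3,3] shift to the 7,4'-bis(1,1-dimethylallyl) ether. Both O–C(tert) bonds are then cut back to 3,5,3'-tri-O-acetylquercetin and to quercetin.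
- **Forward:** rings A, B and C come intact with quercetin. The sequence is peracetylation, twofold thiolysis at O7/O4', twofold Pd reverse O-prenylation, one twofold aromatic Claisen shift, and ammonolysis.
- **Stereochemistry:** none to set. The sp3 carbons of the dienone intermediates disappear on rearomatisation.

Key step: step 5

Remark: the SMILES holds no stereocentre and no stereogenic double bond, so the target is achiral and "single enantiomer" means the compound itself; quercetin is taken as a bulk commercial chemical.

Step 1
Reactants: 1 quercetin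
Product: 2 quercetin 3,5,7,3',4'-pentaacetate
Conditions: Ac2O, pyridine, DMAP (cat.), rt
Reagents that add atoms: acetic anhydride, CC(=O)OC(C)=O
Why: Exhaustive O-acylation under nucleophilic catalysis masks all five hydroxyls, the chelated 5-OH included, and turns the differences in phenol acidity into differences in ester lability.

Step 2
Reactants: 2 quercetin pentaacetate
Product: 3 3,5,3'-tri-O-acetylquercetin (free 7-OH and 4'-OH)
Conditions: PhSH (2.3 equiv), imidazole (cat.), NMP, 0 °C to rt
Reagents that add atoms: none
Why: In this chemoselective thiolysis of aryl acetates the rate follows the leaving-group ability of the aryloxide, and O7 and O4' are the two oxygens conjugated with C4=O, which is the same order (7 > 4' > 3' >> 3, 5) that governs the classical deacetylative alkylation of flavonol acetates.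

Step 3
Reactants: 4 2-methylbut-3-en-2-ol
Product: 6 tert-butyl 2-methylbut-3-en-2-yl carbonate, via lithium 2-methylbut-3-en-2-olate 5 (not isolated)
Conditions: n-BuLi, THF, −78 to 0 °C; then Boc2O, 0 °C to rt
Reagents that add atoms: di-tert-butyl dicarbonate, CC(C)(C)OC(=O)OC(=O)OC(C)(C)C; n-butyllithium, [Li]CCCC (lithium of 5 only)
Why: Alkoxycarbonylation of a preformed tertiary lithium alkoxide with Boc2O is the standard way to mixed tert-allyl carbonates and avoids ionisation of the tertiary allylic alcohol.

Step 4
Reactants: 3 3,5,3'-tri-O-acetylquercetin; 6 tert-butyl 2-methylbut-3-en-2-yl carbonate (two molecules enter)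
Product: 7 3,5,3'-tri-O-acetyl-7,4'-bis-O-(1,1-dimethylallyl)quercetin
Conditions: 6 (3 equiv), Pd(PPh3)4 (10 mol %), THF, 0–5 °C
Reagents that add atoms: none
Why: In this Tsuji–Trost O-allylation (reverse prenylation) ionisation of 6 gives a π-prenyl-palladium cation, CO2 and tert-butoxide, the alkoxide deprotonates the phenol, and at low temperature the aryloxide attacks the more substituted terminus under kinetic control, as known for polyhydroxyxanthones, with no external base present to disturb the acetates.

Step 5
Reactants: 7 3,5,3'-tri-O-acetyl-7,4'-bis-O-(1,1-dimethylallyl)quercetin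
Product: 11 3,5,3'-tri-O-acetyl-8,5'-diprenylquercetin, via ring-A ortho-dienone 8 (not isolated), via 8-prenyl mono-shift phenol 9 (not isolated), via ring-B ortho-dienone 10 (not isolated)
Conditions: DMF (amine-free, degassed), 120 °C, Ar
Reagents that add atoms: none
Why: Both aryl 1,1-dimethylallyl ethers undergo a concerted aromatic Claisen [3,3] shift through a chair-like six-membered transition state in which the terminal =CH2 bonds to the ortho carbon as the O–C(tert) bond breaks, so each C5 unit is transposed and arrives as the linear 3-methylbut-2-enyl group, and dienones 8 and 10 then enolise, which makes each shift irreversible (ring A is drawn first, but the order does not matter). The closest known reaction type is the thermal ortho-Claisen rearrangement of 1,1-dimethylallyl ethers of 7-hydroxycoumarins and of 1-acyloxy-3-hydroxyxanthones in hot polar aprotic solvent, which places prenyl on the carbon next to the heterocyclic oxygen. No ring is closed, and the only new stereocentres (C8 in 8, C5' in 10) form racemic and are erased on rearomatisation, so no stereocontrol is needed. Ring A needs C8 over C6: with O5 acetylated there is no O5–H···O=C4 chelate to fix a C6=C7 bond, the fused benzopyranone keeps the higher π-bond order in C7–C8 (as in 2-naphthyl allyl ethers), and C6 is shielded by the 5-acetoxy group whereas C8 is flanked only by endocyclic O1. Ring B needs C5' over C3': C3' carries the acetoxy group, so a shift to it gives a blocked dienone that cannot enolise and can only revert, and the material funnels to C5'. The gem-dimethyl group and the electron-poor aryloxy groups, both conjugated with C4=O, lower the barrier enough for 120 °C, which is below the range where o-prenylphenols cyclise to chromans, and the neutral medium spares the acetates and the new trisubstituted alkenes.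

Step 6
Reactants: 11 3,5,3'-tri-O-acetyl-8,5'-diprenylquercetin
Product: 12 broussonol D
Conditions: NH3 (7 M in MeOH), Ar, 0 °C to rt; evaporation
Reagents that add atoms: none
Why: Ammonolysis of the two aryl acetates and the enol acetate needs only a volatile base and no acidic work-up, so the o-prenylphenols cannot cyclise to chromans, exclusion of air protects the catechol and the 3-hydroxychromone, and any acetyl migration between O3' and O4' in 11 has no consequence.

**Compound list**
1 | quercetin (3,5,7,3',4'-pentahydroxyflavone) | O=c1c(O)c(-c2ccc(O)c(O)c2)oc2cc(O)cc(O)c12 | starting material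
2 | quercetin 3,5,7,3',4'-pentaacetate | CC(=O)Oc1cc(OC(C)=O)c2c(=O)c(OC(C)=O)c(-c3ccc(OC(C)=O)c(OC(C)=O)c3)oc2c1 | intermediate
3 | 3,5,3'-tri-O-acetylquercetin (7-OH and 4'-OH free) | CC(=O)Oc1cc(O)cc2oc(-c3ccc(O)c(OC(C)=O)c3)c(OC(C)=O)c(=O)c12 | intermediate
4 | 2-methylbut-3-en-2-ol | CC(C)(O)C=C | starting material
5 | lithium 2-methylbut-3-en-2-olate | [Li+].[O-]C(C)(C)C=C | intermediate
6 | tert-butyl 2-methylbut-3-en-2-yl carbonate | CC(C)(C)OC(=O)OC(C)(C)C=C | intermediate
7 | 3,5,3'-tri-O-acetyl-7,4'-bis-O-(1,1-dimethylallyl)quercetin | CC(=O)Oc1cc(OC(C)(C)C=C)cc2oc(-c3ccc(OC(C)(C)C=C)c(OC(C)=O)c3)c(OC(C)=O)c(=O)c12 | intermediate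
8 | ring-A ortho-dienone (C7 ketone, sp3 C8 bearing H and prenyl, racemic; ring B still the 4'-tert-allyl ether) | CC(=O)OC1=CC(=O)C(CC=C(C)C)C2=C1C(=O)C(OC(C)=O)=C(c1ccc(OC(C)(C)C=C)c(OC(C)=O)c1)O2 | intermediate
9 | 3,5,3'-tri-O-acetyl-8-prenyl-4'-O-(1,1-dimethylallyl)quercetin | CC(=O)Oc1cc(O)c(CC=C(C)C)c2oc(-c3ccc(OC(C)(C)C=C)c(OC(C)=O)c3)c(OC(C)=O)c(=O)c12 | intermediate
10 | ring-B ortho-dienone (C4' ketone, sp3 C5' bearing H and prenyl, racemic; ring A already 8-prenyl-7-OH) | CC(=O)Oc1cc(O)c(CC=C(C)C)c2oc(C3=CC(CC=C(C)C)C(=O)C(OC(C)=O)=C3)c(OC(C)=O)c(=O)c12 | intermediate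
11 | 3,5,3'-tri-O-acetyl-8,5'-diprenylquercetin | CC(=O)Oc1cc(O)c(CC=C(C)C)c2oc(-c3cc(CC=C(C)C)c(O)c(OC(C)=O)c3)c(OC(C)=O)c(=O)c12 | intermediate
12 | broussonol D (8,5'-diprenylquercetin, achiral) | CC(C)=CCc1cc(-c2oc3c(CC=C(C)C)c(O)cc(O)c3c(=O)c2O)cc(O)c1O | target

**Total step count:** 6. **Longest linear sequence:** 5 (steps 1, 2, 4, 5, 6).

**Steps most likely to fail**

**Step 5.**
- **Risk:** ring-A site selectivity may erode through a competing shift to C6. The tert-allyl ethers may also fragment and lose the C5 unit before the shift.
- **Fallback:** sigmatropic O-to-C transfer is replaced by cross-coupling, so the site of each C–C bond is fixed in a separable aryl halide. It sets out from 3. Twofold electrophilic ortho-iodination, directed by the free 7-OH and 4'-OH (NIS, cat. TFA, MeCN, 0 °C), should give 8,5'-diiodo-3,5,3'-tri-O-acetylquercetin F1. A twofold Stille coupling with tributyl(3-methylbut-2-enyl)stannane (Pd(PPh3)4, DMF, 90 °C) then comes back to the route at 11.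

**Step 2.**
- **Risk:** thiolysis may discriminate poorly between the 4'-acetate and the 3'- or 3-acetates. Acetyl may also migrate between O3' and O4' in the catechol monoester.
- **Fallback:** the liberated aryloxides are trapped as they form, so the pattern is locked in a stable compound that can be purified. It sets out from 2. Deacetylative benzylation (BnBr, KI, K2CO3, acetone, reflux) should give 7,4'-di-O-benzyl-3,5,3'-tri-O-acetylquercetin F2. Neutral hydrogenolysis (H2, Pd/C, EtOAc/THF), run before any alkene is present, comes back to the route at 3.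

**Step 4.**
- **Risk:** the aryloxide may attack the unsubstituted allyl terminus. Palladium may re-ionise the tert-ether and drain it to the linear prenyl ether. The transient alkoxide may scramble the acetates.
- **Fallback:** an electrophile is used that can react only at the tertiary carbon. It sets out from 3. Copper-catalysed propargylic etherification with 3-chloro-3-methylbut-1-yne (CuCl2 cat., DBU, MeCN, −5 °C) should give 3,5,3'-tri-O-acetyl-7,4'-bis-O-(1,1-dimethylpropargyl)quercetin F3. Semihydrogenation over Lindlar catalyst (H2, quinoline, EtOAc) comes back to the route at 7.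

**Further compounds**
F1 | step 5 | 8,5'-diiodo-3,5,3'-tri-O-acetylquercetin | CC(=O)Oc1cc(O)c(I)c2oc(-c3cc(I)c(O)c(OC(C)=O)c3)c(OC(C)=O)c(=O)c12
F2 | step 2 | 7,4'-di-O-benzyl-3,5,3'-tri-O-acetylquercetin | CC(=O)Oc1cc(OCc3ccccc3)cc2oc(-c3ccc(OCc4ccccc4)c(OC(C)=O)c3)c(OC(C)=O)c(=O)c12
F3 | step 4 | 3,5,3'-tri-O-acetyl-7,4'-bis-O-(1,1-dimethylpropargyl)quercetin | CC(=O)Oc1cc(OC(C)(C)C#C)cc2oc(-c3ccc(OC(C)(C)C#C)c(OC(C)=O)c3)c(OC(C)=O)c(=O)c12
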